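With a small charge of starting material you want to know, before weighing anything, how much partner the solid reagent releases in a given time, and the earlier runs allow an estimate.

| flask | starting material | solid reagent | temperature | remark | time |
|---|---|---|---|---|---|
| grey | 0.055 M | 0.11 M | 8 °C | run made earlier |  |
| ochre | 0.22 M | 0.11 M | 24 °C | run made earlier |  |
| green | 0.11 M | 0.22 M | 8 °C | run made earlier |  |
| south | 0.11 M | 0.110 M | 30 °C |  | 80 min |
| north-east | 0.11 M | 0.110 M | 0 °C |  | 80 min |

| run | time / min | target / % | over-reaction product / % | starting material / % |
|---|---|---|---|---|
| grey | 40.0 | 19 | 0 | 78 |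
| grey | 80.0 | 34 | 0 | 64 |
| grey | 120 | 42 | 6 | 55 |
| grey | 150 | 43 | 5 | 49 |
| grey | 180 | 45 | 4 | 45 |
| ochre | 12.0 | 3 | 0 | 99 |
| ochre | 25.0 | 4 | 0 | 94 |
| ochre | 40.0 | 5 | 2 | 93 |
| ochre | 50.0 | 8 | 0 | 94 |
| ochre | 60.0 | 8 | 0 | 90 |
| green | 40.0 | 12 | 1 | 90 |
| green | 80.0 | 25 | 2 | 77 |
| green | 120 | 26 | 1 | 71 |
| green | 150 | 32 | 2 | 66 |
| green | 180 | 36 | 1 | 61 |

(standard deviation of a reading: 2 percentage points)

- solid reagent is a solid; its amount is given per volume of the solution
- what was read earlier has a scatter of 2 percentage points, one standard deviation
- steps thought possible: partner + target -> over-reaction product; solid reagent <-> partner; starting material + partner <-> target + by-product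
- at the start none of the solid reagent is in solution

- which flask leads in share of target in all that became target or over-reaction product ("all alike" within 1.5 percentage points) (south / north-east / all alike)
- share of target in all that became target or over-reaction product, south
- share of target in all that became target or over-reaction product, north-east

Read the tables run against run as target formed per minute. The grey run gives 2.61 × 10⁻⁴ M/min at its first reading, the green run 3.30 × 10⁻⁴ M/min at its first, and the ochre run 2.93 × 10⁻⁴ M/min at its last. Yet the charge runs from 0.055 M to 0.22 M and the temperature from 8 °C to 24 °C. The highest of these readings is 1.26 times the lowest, so dissolution of the solid reagent looks like the rate-limiting step.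

I take their mean, 2.95 × 10⁻⁴ M/min, as the supply rate, a reading that carries their scatter. Multiplied by the time, it gives the dose, my estimate of the concentration of partner handed into solution up to that time: 0.0236 M at 80 min. That is 21.4% of the starting material charged, and the solid charge stands above it. My reckoning therefore gives south and north-east the same dose, but it does not say how each flask divides that dose.

The forecast puts north-east ahead, at 98% (94% to 100%) against 95% for south (88% to 99%). Its ground for south: “if over-reaction has the higher activation energy, as is likely but unproven”.

The simulation puts north-east ahead, at 99.7% against 88.6% for south.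

    partner + target → over-reaction product (k = 0.0312 /M/min, Ea = 59.0 kJ/mol)
    solid reagent ⇌ partner, rate k2*(cs2 - [partner]) while solid is left; crystals form when [partner] > cs2 (solubility = 0.0610 M, k = 0.00645 /min)
    starting material + partner ⇌ target + by-product (K = 2.40, k = 4.41 /M/min, Ea = 53.0 kJ/mol, ΔH = −53.0 kJ/mol)
    (constants at 0 °C)

Against the reckoned dose of 0.0236 M, south has lost 0.0290 M from its solid by 80.0 min and north-east 0.0305 M. At that time north-east holds 0.0262 M of by-product with 0.00417 M of free partner, while south holds 0.0164 M with 0.0107 M, so south has more free partner on less by-product. A neighbour like north-east kept at 25 °C receives the same reckoned dose and has lost 0.0293 M from its solid by 80.0 min. It holds 0.0182 M of by-product with 0.00989 M of free partner, and its share of target stands at 93.0%.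

The earlier runs and the new flask were generated by integration with constants of no real substance, and the scatter is random.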